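**Assumption (one line):** names use daucane locants (C1 = ring-fusion carbon bearing CH3, C2, C3, C4 = carbinol bearing isopropyl, C5 = ring-fusion CH, C6 = ester carbinol, C7, C8(CH3)=C9, C10); β is the face of the C1 methyl; "trinor" means without the three isopropyl carbons; the target is (1R,4R,5S,6S), trans-fused, 4β-OH, 6α-O-acyl; the three numbered starting materials are taken as catalogue chemicals.

## Retrosynthetic overview

- Target ⇐ aryl silyl ether ⇐ 4β-hydroxy-6-ketone + silyl-protected p-coumaraldehyde: a samarium-catalysed Tishchenko reduction with acyl shift makes the ester C–O bond and sets C6.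
- 4β-Hydroxy-6-ketone ⇐ 4β,5β-epoxy-6β-ol by anti 1,2-hydride shift (sets C5) ⇐ hydroxyl-directed epoxidation (sets the C4–O bond) of the 4-en-6β-ol ⇐ CBS reduction of the 4-en-6-one.
- 4-En-6-one ⇐ Stork–Danheiser isopropylation of a bicyclic vinylogous ester ⇐ bicyclic 1,3-diketone ⇐ ring-closing metathesis (seven-membered ring, formed second).
- Metathesis precursor ⇐ asymmetric copper-catalysed methyl conjugate addition / enolate C-acylation on 3-allylcyclopent-2-enone (sets C1; the five-membered ring is present from the start).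

## Route

Step 1
Reactants: 1 3-ethoxycyclopent-2-en-1-one
Product: 3 3-allylcyclopent-2-en-1-one, via tertiary allylic alkoxide 2 (not isolated)
Conditions: allylMgBr (1.2 equiv), THF, −78 → 0 °C; then 1 M HCl, 0 °C
Reagents that add atoms: allylmagnesium bromide, C=CC[Mg]Br
Why: Stork–Danheiser sequence, in which the Grignard reagent adds 1,2 to the vinylogous ester and acid hydrolysis of the enol ether with loss of ethanol transposes the carbonyl; no stereocentre is formed.

Step 2
Reactants: 3 3-allylcyclopent-2-en-1-one; 4 3-methylbut-3-enoic acid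
Product: 8 (3R)-3-allyl-3-methyl-2-(3-methylbut-3-enoyl)cyclopentan-1-one, via dimethylaluminium enolate 5 (not isolated), via lithium aluminate enolate 6 (not isolated), via acyl imidazole 7 (not isolated)
Conditions: AlMe3 (1.4 equiv), copper thiophene-2-carboxylate (5 mol %), chiral biphenol phosphoramidite L* (10 mol %, the enantiomer that gives R at the new centre), Et2O, −30 °C; MeLi (1.4 equiv), THF, −78 °C; then 7 (from 4 and 1,1'-carbonyldiimidazole, THF, rt), −78 → −20 °C; aq. HCl
Reagents that add atoms: trimethylaluminium, C[Al](C)C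
Why: Copper-catalysed asymmetric conjugate addition of a methyl–aluminium reagent to a β-substituted cyclopentenone is an established route to all-carbon quaternary centres, the phosphoramidite–copper complex choosing the enone face so that C1 becomes R, and the regiodefined enolate, made more nucleophilic as its lithium aluminate, is C-acylated (crossed Claisen condensation) between the carbonyl and the new quaternary carbon; the acidic C5 of the 1,3-diketone needs no control.

Step 3
Reactants: 8 (3R)-3-allyl-3-methyl-2-(3-methylbut-3-enoyl)cyclopentan-1-one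
Product: 9 (1R)-11,12,13-trinordauc-8-ene-4,6-dione
Conditions: second-generation Hoveyda–Grubbs catalyst (5 mol %), toluene (0.005 M), 80 °C
Reagents that add atoms: none
Why: Ring-closing metathesis of the allyl group with the 1,1-disubstituted olefin closes the seven-membered ring as the trisubstituted C8=C9 olefin with loss of ethene; C1 is untouched.

Step 4
Reactants: 9 (1R)-11,12,13-trinordauc-8-ene-4,6-dione
Product: 10 (1R)-6-methoxy-11,12,13-trinordauca-5,8-dien-4-one
Conditions: TMSCHN2 (1.5 equiv), MeOH–toluene (1:4), 0 °C → rt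
Reagents that add atoms: (trimethylsilyl)diazomethane, C[Si](C)(C)C=[N+]=[N-]
Why: O-Methylation of the enolised 1,3-diketone by diazomethane generated in the flask; the enol double bond lies exocyclic to the cyclopentanone (the preferred tautomer of 2-acylcyclopentanones), so the methyl ends on the C6 oxygen and C4 stays a ketone.

Step 5
Reactants: 10 (1R)-6-methoxy-11,12,13-trinordauca-5,8-dien-4-one
Product: 12 (1R)-dauca-4,8-dien-6-one, via tertiary allylic alkoxide 11 (not isolated)
Conditions: i-PrLi (1.5 equiv), CeCl3 (1.6 equiv), THF, −78 °C; then 1 M HCl, THF, 0 °C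
Reagents that add atoms: isopropyllithium, CC(C)[Li]
Why: Second Stork–Danheiser sequence, in which the organocerium reagent adds 1,2 to the C4 ketone without enolisation and acid-induced loss of methanol moves the carbonyl to C6 and the double bond to C4=C5, placing isopropyl on C4.

Step 6
Reactants: 12 (1R)-dauca-4,8-dien-6-one
Product: 13 (1R,6R)-dauca-4,8-dien-6-ol (6β-OH)
Conditions: (S)-2-methyl-CBS-oxazaborolidine (20 mol %), catecholborane (1.5 equiv), toluene, −78 °C
Reagents that add atoms: none
Why: Corey–Bakshi–Shibata reduction, in which the oxazaborolidine treats the fully substituted alkenyl carbon C5 as the large and C7H2 as the small ketone substituent and delivers hydride to the α face (also the face away from the angular methyl), giving the 6R (6β) alcohol.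

Step 7
Reactants: 13 (1R,6R)-dauca-4,8-dien-6-ol
Product: 14 (1R,4R,5S,6R)-4,5-epoxydauc-8-en-6-ol (4β,5β-epoxide, 6β-OH)
Conditions: VO(acac)2 (5 mol %), t-BuOOH (1.1 equiv), CH2Cl2, 0 °C
Reagents that add atoms: tert-butyl hydroperoxide, CC(C)(C)OO
Why: Hydroxyl-directed vanadium-catalysed epoxidation, in which the C6 vanadate ester can reach only the β face of the tetrasubstituted C4=C5 olefin (allylic strain keeps the C6 oxygen on that side), so the C4–O bond is formed in the β configuration of the target, and the allylic olefin reacts faster than the homoallylic C8=C9 olefin.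

Step 8
Reactants: 14 (1R,4R,5S,6R)-4,5-epoxydauc-8-en-6-ol
Product: 17 (1R,4R,5R)-4-hydroxydauc-8-en-6-one (4β-OH, 5α-H), via epoxy silyl ether 15 (not isolated), via silyloxy ketone 16 (not isolated)
Conditions: TMSOTf (2.2 equiv), i-Pr2NEt (2.5 equiv), CH2Cl2, −78 → −40 °C; then citric acid, MeOH, 0 °C
Reagents that add atoms: none
Why: Semipinacol rearrangement of a 2,3-epoxy silyl ether (non-aldol aldol process), in which silyl triflate activation of the epoxide lets H6, lying anti-periplanar to the C5–O bond in the ring-allowed conformer of the 6R epimer, migrate to C5 with inversion, so C5 receives its α hydrogen stereospecifically, C6 becomes the ketone and the β oxygen stays on C4.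

Step 9
Reactants: 18 4-(tert-butyldimethylsilyloxy)benzaldehyde
Product: 19 (2E)-3-[4-(tert-butyldimethylsilyloxy)phenyl]prop-2-enal
Conditions: Ph3P=CHCHO (1.1 equiv), toluene, 80 °C
Reagents that add atoms: (triphenylphosphoranylidene)acetaldehyde, O=CC=P(c1ccccc1)(c1ccccc1)c1ccccc1
Why: Wittig olefination with a carbonyl-stabilised ylide, which gives the E enal.

Step 10
Reactants: 17 (1R,4R,5R)-4-hydroxydauc-8-en-6-one; 19 (2E)-3-[4-(tert-butyldimethylsilyloxy)phenyl]prop-2-enal
Product: 22 (1R,4R,5S,6S)-4-hydroxydauc-8-en-6-yl (2E)-3-[4-(tert-butyldimethylsilyloxy)phenyl]prop-2-enoate, via samarium hemiacetal 20 (not isolated), via tertiary cinnamate 21 (not isolated)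
Conditions: SmI2 (30 mol %), 19 (3 equiv), THF, −10 °C → rt, 16 h
Reagents that add atoms: none
Why: Proposed new method: an Evans–Tishchenko reduction run on a tertiary β-hydroxy ketone with an α,β-unsaturated aldehyde and coupled to 1,3-acyl transfer in the same flask — the trivalent samarium alkoxide of the C4 hydroxyl adds to the aldehyde, the hemiacetal C–H is delivered through a six-membered chair to the β face of the C6 ketone (giving the 6α oxygen, anti to the 4β oxygen), and the resulting C6 samarium alkoxide attacks the crowded tertiary cinnamate through a six-membered ortho ester so that the acyl group settles on the secondary C6 oxygen; the closest known reactions are the Evans–Tishchenko reduction of secondary β-hydroxy ketones with saturated or aromatic aldehydes and base-mediated acyl migration in 1,3-diol monoesters.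

Step 11
Reactants: 22 (1R,4R,5S,6S)-4-hydroxydauc-8-en-6-yl (2E)-3-[4-(tert-butyldimethylsilyloxy)phenyl]prop-2-enoate
Product: 23 (1R,4R,5S,6S)-4-hydroxydauc-8-en-6-yl (2E)-3-(4-hydroxyphenyl)prop-2-enoate (target, CNP0265426.1)
Conditions: TBAF (1.1 equiv), AcOH (1.2 equiv), THF, 0 °C
Reagents that add atoms: none
Why: Buffered fluoride cleaves the aryl silyl ether selectively, leaving the cinnamate ester, the tertiary alcohol and all four stereocentres untouched (silyl ether deprotection).

## Compound list

1 | 3-ethoxycyclopent-2-en-1-one | CCOC1=CC(=O)CC1 | starting material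
2 | 1-allyl-3-ethoxycyclopent-2-en-1-ol, formed as its bromomagnesium alkoxide (not isolated) | C=CCC1(O)C=C(OCC)CC1 | intermediate
3 | 3-allylcyclopent-2-en-1-one | C=CCC1=CC(=O)CC1 | intermediate
4 | 3-methylbut-3-enoic acid | CC(=C)CC(=O)O | starting material
5 | dimethylaluminium enolate of (R)-3-allyl-3-methylcyclopentanone, enolate double bond towards the quaternary carbon (not isolated) | C=CC[C@@]1(C)CCC(O[Al](C)C)=C1 | intermediate
6 | lithium trimethylaluminate of the same (R)-enolate (not isolated) | [Li+].C=CC[C@@]1(C)CCC(O[Al-](C)(C)C)=C1 | intermediate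
7 | 1-(3-methylbut-3-enoyl)imidazole (not isolated) | CC(=C)CC(=O)n1ccnc1 | intermediate
8 | (3R)-3-allyl-3-methyl-2-(3-methylbut-3-enoyl)cyclopentan-1-one (keto–enol mixture) | C=CC[C@@]1(C)CCC(=O)C1C(=O)CC(C)=C | intermediate
9 | (1R)-11,12,13-trinordauc-8-ene-4,6-dione (keto–enol mixture) | CC1=CC[C@@]2(C)CCC(=O)C2C(=O)C1 | intermediate
10 | (1R)-6-methoxy-11,12,13-trinordauca-5,8-dien-4-one | CC1=CC[C@@]2(C)CCC(=O)C2=C(OC)C1 | intermediate
11 | (1R)-6-methoxydauca-5,8-dien-4-ol, formed as its metal alkoxide, C4 epimers (not isolated) | CC1=CC[C@@]2(C)CCC(O)(C(C)C)C2=C(OC)C1 | intermediate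
12 | (1R)-dauca-4,8-dien-6-one | CC1=CC[C@@]2(C)CCC(C(C)C)=C2C(=O)C1 | intermediate
13 | (1R,6R)-dauca-4,8-dien-6-ol (6β-OH) | CC1=CC[C@@]2(C)CCC(C(C)C)=C2[C@H](O)C1 | intermediate
14 | (1R,4R,5S,6R)-4,5-epoxydauc-8-en-6-ol (4β,5β-epoxide, 6β-OH) | CC1=CC[C@@]2(C)CC[C@]3(C(C)C)O[C@]23[C@H](O)C1 | intermediate
15 | 6-O-trimethylsilyl ether of 14 (not isolated) | CC1=CC[C@@]2(C)CC[C@]3(C(C)C)O[C@]23[C@H](O[Si](C)(C)C)C1 | intermediate
16 | 4-O-trimethylsilyl ether of 17 (not isolated) | CC1=CC[C@@]2(C)CC[C@@](O[Si](C)(C)C)(C(C)C)[C@@H]2C(=O)C1 | intermediate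
17 | (1R,4R,5R)-4-hydroxydauc-8-en-6-one (4β-OH, 5α-H, trans-fused) | CC1=CC[C@@]2(C)CC[C@@](O)(C(C)C)[C@@H]2C(=O)C1 | intermediate
18 | 4-(tert-butyldimethylsilyloxy)benzaldehyde | CC(C)(C)[Si](C)(C)Oc1ccc(C=O)cc1 | starting material
19 | (2E)-3-[4-(tert-butyldimethylsilyloxy)phenyl]prop-2-enal | CC(C)(C)[Si](C)(C)Oc1ccc(/C=C/C=O)cc1 | intermediate
20 | hemiacetal of 19 on the C4 oxygen of 17, formed as its samarium alkoxide (not isolated) | CC1=CC[C@@]2(C)CC[C@@](OC(O)/C=C/c3ccc(O[Si](C)(C)C(C)(C)C)cc3)(C(C)C)[C@@H]2C(=O)C1 | intermediate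
21 | (1R,4R,5S,6S)-6-hydroxydauc-8-en-4-yl (2E)-3-[4-(tert-butyldimethylsilyloxy)phenyl]prop-2-enoate (not isolated) | CC1=CC[C@@]2(C)CC[C@@](OC(=O)/C=C/c3ccc(O[Si](C)(C)C(C)(C)C)cc3)(C(C)C)[C@@H]2[C@@H](O)C1 | intermediate
22 | (1R,4R,5S,6S)-4-hydroxydauc-8-en-6-yl (2E)-3-[4-(tert-butyldimethylsilyloxy)phenyl]prop-2-enoate | CC1=CC[C@@]2(C)CC[C@@](O)(C(C)C)[C@@H]2[C@@H](OC(=O)/C=C/c2ccc(O[Si](C)(C)C(C)(C)C)cc2)C1 | intermediate
23 | (1R,4R,5S,6S)-4-hydroxydauc-8-en-6-yl (2E)-3-(4-hydroxyphenyl)prop-2-enoate | CC1=CC[C@@]2(C)CC[C@@](O)(C(C)C)[C@@H]2[C@@H](OC(=O)/C=C/c2ccc(O)cc2)C1 | target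

## Step count and risks

Total step count: 11. Longest linear sequence: 10 (steps 1–8, 10, 11; step 9 is the side branch).

The three steps most likely to fail:

**Step 10 (the proposed new step).** The tertiary alkoxide may not form the hemiacetal, the enal may react at samarium in other ways, or the acyl shift may stall at 21. Fallback, from 17 back to 23, with known chemistry: Me4NBH(OAc)3 in MeCN–AcOH at −30 °C (Evans–Saksena delivery of hydride from the C4 alkoxyborohydride to the β face of C6) gives dauc-8-ene-4β,6α-diol F7. Yamaguchi esterification of the secondary hydroxyl with commercial (E)-4-acetoxycinnamic acid gives (1R,4R,5S,6S)-4-hydroxydauc-8-en-6-yl (2E)-3-(4-acetoxyphenyl)prop-2-enoate F8. Pyrrolidine in CH2Cl2 removes the phenolic acetate and gives 23.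

**Step 2 (one-flask conjugate addition and C-acylation).** The aluminate enolate may be O-acylated or may simply deprotonate the β,γ-unsaturated acyl donor. Fallback, from 3 back to 8: run the same copper-catalysed methyl addition but quench with TMSCl and isolate the silyl enol ether (R)-3-allyl-3-methyl-1-(trimethylsilyloxy)cyclopent-1-ene F1. A BF3·OEt2-mediated Mukaiyama aldol addition to freshly made 3-methylbut-3-enal F2 (Dess–Martin oxidation of 3-methylbut-3-en-1-ol) gives the aldol (3R)-3-allyl-2-(1-hydroxy-3-methylbut-3-en-1-yl)-3-methylcyclopentan-1-one F3, whose diastereomers do not matter. Dess–Martin oxidation of F3 gives 8.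

**Step 8 (hydride shift on a fully substituted epoxide).** Ionisation at C4 instead of C5, or migration of the skipped C8=C9 olefin into conjugation, could compete. Fallback, from 14 back to 17, replacing the stereospecific shift by thermodynamic control at C5: Dess–Martin oxidation of 14 gives 4β,5β-epoxydauc-8-en-6-one F4. SmI2 in THF–MeOH at −78 °C cleaves the C5–O bond (the oxygen stays on C4) and gives 17 mixed with its C5 epimer (1R,4R,5S)-4-hydroxydauc-8-en-6-one F5. DBU then moves the ring olefin into conjugation and equilibrates C5 to the trans-fused isomer in which C6 is anti to isopropyl, giving 4β-hydroxy-5αH-dauc-7-en-6-one F6. Kinetic deconjugation (lithium diisopropylamide, then AcOH at −78 °C) returns 17.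

## Further compounds

F1 | step 2 | (R)-3-allyl-3-methyl-1-(trimethylsilyloxy)cyclopent-1-ene | C=CC[C@@]1(C)CCC(O[Si](C)(C)C)=C1
F2 | step 2 | 3-methylbut-3-enal | CC(=C)CC=O
F3 | step 2 | (3R)-3-allyl-2-(1-hydroxy-3-methylbut-3-en-1-yl)-3-methylcyclopentan-1-one | C=CC[C@@]1(C)CCC(=O)C1C(O)CC(C)=C
F4 | step 8 | (1R)-4β,5β-epoxydauc-8-en-6-one | CC1=CC[C@@]2(C)CC[C@]3(C(C)C)O[C@]23C(=O)C1
F5 | step 8 | (1R,4R,5S)-4-hydroxydauc-8-en-6-one (C5 epimer of 17, cis-fused) | CC1=CC[C@@]2(C)CC[C@@](O)(C(C)C)[C@H]2C(=O)C1
F6 | step 8 | (1S)-4β-hydroxy-5αH-dauc-7-en-6-one | CC=1CC[C@@]2(C)CC[C@@](O)(C(C)C)[C@@H]2C(=O)C=1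
F7 | step 10 | (1R,4R,5S,6S)-dauc-8-ene-4,6-diol (4β,6α-diol) | CC1=CC[C@@]2(C)CC[C@@](O)(C(C)C)[C@@H]2[C@@H](O)C1
F8 | step 10 | (1R,4R,5S,6S)-4-hydroxydauc-8-en-6-yl (2E)-3-(4-acetoxyphenyl)prop-2-enoate | CC1=CC[C@@]2(C)CC[C@@](O)(C(C)C)[C@@H]2[C@@H](OC(=O)/C=C/c2ccc(OC(C)=O)cc2)C1
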